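**Plan**

1. Retrosynthesis: remove eight O-benzyl and two O-silyl groups; take the upper C3 carbinol back to a 4-aryl-flavan-3-one; cut the interflavan C4–C6′ bond (enol triflate + arylboronate); trace both halves to one enol triflate 11; cut its pyran ring at O1–C8a and C2–C3 together, giving aldehyde 7 and ring-A diene 6.
2. Forward: ring A is bought as pyrogallol and carried as a dihydro ring (cyclohexenone vinylogous ester), acylated at C4a. Ring C closes on the ring-B aldehyde in step 5, then ring A is aromatised. The lower unit is finished from 11 and coupled to a second molecule of 11.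
3. Enabling feature: ring A carries oxygen on three adjacent carbons (C7, C8, C8a) and its only carbon branch on C4a. Its dihydro form is therefore an acylated vinylogous ester in which C8a is a carbonyl carbon, and C3=C4(OSi)–C4a=C8a(OSi) is a 1,3-dioxygenated diene: the C3 end takes the aldehyde carbon (C2), the C8a end takes the aldehyde oxygen (O1).
4. Stereochemistry: C2 of both units comes from the Ti(OiPr)4/BINOL-catalysed step. Lower C3′ and C4′ come from one hydroboration anti to the C2′ aryl. Upper C4 is set by protonation anti to the C2 aryl, and upper C3 by a bulky hydride anti to both aryl groups.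

Key step: step 5

Remark: flavan numbering is used for both units (primes for the lower unit); compounds 4 and 7 are taken as purchasable; CIP letters at C3 and C4 change with the O-substituents although the geometry does not, so cis/trans relations are given as well and the SMILES decide.

**Route**

Step 1
Reactants: 1 pyrogallol
Product: 2 2,3-dihydroxycyclohex-2-en-1-one (dihydropyrogallol)
Conditions: H2 (100 bar), Ni sponge catalyst, aq NaOH (1 equiv), 50 °C; then HCl
Reagents that add atoms: none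
Why: partial heterogeneous hydrogenation of the pyrogallol monoanion should stop at the enolate of the 2-hydroxy-1,3-dione, giving ring A at the dihydro level with its three adjacent oxygens in place.

Step 2
Reactants: 2 2,3-dihydroxycyclohex-2-en-1-one
Product: 3 2,3-bis(benzyloxy)cyclohex-2-en-1-one
Conditions: BnBr (2.3 equiv), K2CO3, DMF, 40 °C
Reagents that add atoms: benzyl bromide BrCc1ccccc1
Why: double Williamson O-alkylation of the vinylogous-acid hydroxyl and the enol hydroxyl should give the bis-benzyl vinylogous ester, O-alkylation being favoured because the central carbon already bears oxygen.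

Step 3
Reactants: 3 2,3-bis(benzyloxy)cyclohex-2-en-1-one; 4 ethyl 2-[(tert-butyldimethylsilyl)oxy]acetate
Product: 5 2,3-bis(benzyloxy)-6-{[(tert-butyldimethylsilyl)oxy]acetyl}cyclohex-2-en-1-one (enolised β-diketone)
Conditions: LiN(iPr)2 (2.2 equiv), THF, −78 °C; then 4, −78 → 0 °C; AcOH
Reagents that add atoms: none
Why: kinetic α′-deprotonation of the vinylogous ester at C6 (the future C4a) and crossed Claisen condensation with the α-silyloxy ester install C4 and C3, the second equivalent of base deprotonating the β-diketone to drive the acylation.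

Step 4
Reactants: 5 enolised β-diketone
Product: 6 trimethyl{[(1Z)-1-[3,4-bis(benzyloxy)-2-(trimethylsilyloxy)cyclohexa-1,3-dien-1-yl]-2-[(tert-butyldimethylsilyl)oxy]ethenyl]oxy}silane
Conditions: Me3SiOTf (2.3 equiv), Et3N (3 equiv), Et2O, 0 °C; filtration under argon, no aqueous work-up
Reagents that add atoms: trimethylsilyl trifluoromethanesulfonate C[Si](C)(C)OS(=O)(=O)C(F)(F)F
Why: double soft enolisation and O-silylation of a β-diketone (the standard preparation of 1,3-bis(silyloxy)-1,3-dienes) should give the diene C3=C4–C4a=C8a, since after the first silylation the only acidic C–H next to a carbonyl is at C3; the Z enol ether is expected.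

Step 5
Reactants: 6 bis(silyloxy)diene; 7 3,4-bis(benzyloxy)benzaldehyde
Product: 9 (2R)-2-[3,4-bis(benzyloxy)phenyl]-7,8-bis(benzyloxy)-3-[(tert-butyldimethylsilyl)oxy]-2,3,5,6-tetrahydro-4H-chromen-4-one (C3 epimers), via silylated aldol adduct 8 (not isolated)
Conditions: Ti(OiPr)4 (10 mol %), (S)-BINOL (20 mol %), 4 Å MS, THF, −20 °C; then CF3CO2H, CH2Cl2, 0 °C
Reagents that add atoms: none
Why: The titanium–BINOL complex binds aldehyde 7 and the terminal enol carbon C3 of 6 adds to its Si face (Mukaiyama aldol, bond C2–C3) with silyl transfer to give 8; CF3CO2H then strips the two Me3Si groups, the C2 hydroxyl adds to the ring-A carbonyl carbon C8a and the hemiketal loses water (bond O1–C8a), so that O1 is the former aldehyde oxygen and the overall change is a stepwise oxa-Diels–Alder of C3=C4–C4a=C8a with C=O. The closest known reaction type is the Ti(OiPr)4/BINOL-catalysed aldol of 1,3-bis(silyloxy)-1,3-dienes with aromatic aldehydes followed by acid cyclisation to 2,3-dihydro-4H-pyran-4-ones. Ring C closes by 6-exo-trig hemiketalisation at C8a followed by dehydration to the vinylogous ester. C2 is set by the chiral catalyst (the BINOL enantiomer that exposes the Si face is needed; (S)-BINOL is proposed and is exchanged for (R)-BINOL if a trial shows the opposite sense), while C3 forms as a mixture that is erased in step 7. The step needs reaction at C3 and not at C4a, which is secured because C4a is fully substituted and C3 is the terminus of the dienol ether, and it needs ring closure through O1 without ionisation at benzylic C2, which the brief cold acid treatment and the ready addition–elimination at the vinylogous-acid carbon C8a secure.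

Step 6
Reactants: 9 tetrahydrochromenone
Product: 10 (2R)-2-[3,4-bis(benzyloxy)phenyl]-7,8-bis(benzyloxy)-3-[(tert-butyldimethylsilyl)oxy]chroman-4-one (C3 epimers)
Conditions: DDQ (1.05 equiv), toluene, 0 °C → rt
Reagents that add atoms: none
Why: dehydrogenation of the cyclohexa-1,3-diene ring A by DDQ (hydride abstraction at C6, proton loss at C5) is driven by aromatisation and should leave C2 untouched.

Step 7
Reactants: 10 chroman-4-one
Product: 11 (2R)-2-[3,4-bis(benzyloxy)phenyl]-7,8-bis(benzyloxy)-3-[(tert-butyldimethylsilyl)oxy]-2H-chromen-4-yl trifluoromethanesulfonate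
Conditions: KN(SiMe3)2 added to 10 and N-(5-chloropyridin-2-yl)triflimide, THF, −78 °C
Reagents that add atoms: N-(5-chloropyridin-2-yl)-1,1,1-trifluoro-N-[(trifluoromethyl)sulfonyl]methanesulfonamide FC(F)(F)S(=O)(=O)N(c1ccc(Cl)cn1)S(=O)(=O)C(F)(F)F
Why: enolate O-triflation at the only enolisable position (C3), with in situ trapping at −78 °C to outrun ring opening by β-elimination of the ring-A phenoxide, should give the enol triflate and remove the C3 stereocentre.

Step 8
Reactants: 11 enol triflate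
Product: 12 tert-butyl{[(2R)-2-[3,4-bis(benzyloxy)phenyl]-7,8-bis(benzyloxy)-2H-chromen-3-yl]oxy}dimethylsilane
Conditions: Pd(OAc)2 (5 mol %), PPh3 (10 mol %), HCO2H, Bu3N, DMF, 60 °C
Reagents that add atoms: none
Why: palladium-catalysed formate reduction of an enol triflate (oxidative addition, formate exchange with loss of CO2, reductive elimination) should replace OTf by H and leave the silyl enol ether and C2 intact.

Step 9
Reactants: 12 silyl enol ether
Product: 14 (2R,3R,4S)-2-[3,4-bis(benzyloxy)phenyl]-7,8-bis(benzyloxy)-3-[(tert-butyldimethylsilyl)oxy]chroman-4-ol (2,3-cis-3,4-trans), via C4 alkylborane 13 (not isolated)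
Conditions: BH3·THF, THF, 0 °C; then NaOH, H2O2, 0 °C
Reagents that add atoms: hydrogen peroxide OO (oxygen at C4); borane–tetrahydrofuran B.C1CCOC1 (boron of 13 only)
Why: hydroboration–oxidation of a cyclic silyl enol ether puts boron on C4 (β to oxygen, less substituted) and hydrogen on C3, syn and on the face opposite the C2 aryl group, and oxidation with retention gives the trans 3-silyloxy-4-ol, so C3 (cis to the aryl) and C4 (trans to the 3-oxygen) are both relayed from C2.

Step 10
Reactants: 14 chroman-4-ol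
Product: 15 (2R,3S,4S)-2-[3,4-bis(benzyloxy)phenyl]-7,8-bis(benzyloxy)-3,4-bis[(tert-butyldimethylsilyl)oxy]chromane (2,3-cis-3,4-trans)
Conditions: tBuMe2SiOTf, 2,6-lutidine, CH2Cl2, −78 → 0 °C
Reagents that add atoms: tert-butyldimethylsilyl trifluoromethanesulfonate CC(C)(C)[Si](C)(C)OS(=O)(=O)C(F)(F)F
Why: silylation of the hindered benzylic alcohol with the silyl triflate and a hindered base proceeds without ionisation at C4 and masks this oxygen against hydrogenolysis in step 16.

Step 11
Reactants: 15 bis-silyl ether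
Product: 16 (2R,3S,4S)-6-bromo-2-[3,4-bis(benzyloxy)phenyl]-7,8-bis(benzyloxy)-3,4-bis[(tert-butyldimethylsilyl)oxy]chromane
Conditions: N-bromosuccinimide (1.0 equiv), CH2Cl2, 0 °C, dark
Reagents that add atoms: N-bromosuccinimide O=C1CCC(=O)N1Br
Why: electrophilic aromatic bromination should go to C6 of ring A, which is para to O1 and ortho to the 7-benzyloxy group (the position that couples in the natural dimers), ring B being activated by one para oxygen only.

Step 12
Reactants: 16 aryl bromide
Product: 17 (2R,3S,4S)-2-[3,4-bis(benzyloxy)phenyl]-7,8-bis(benzyloxy)-3,4-bis[(tert-butyldimethylsilyl)oxy]-6-(4,4,5,5-tetramethyl-1,3,2-dioxaborolan-2-yl)chromane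
Conditions: bis(pinacolato)diboron, PdCl2(dppf) (5 mol %), KOAc, 1,4-dioxane, 90 °C
Reagents that add atoms: bis(pinacolato)diboron CC1(C)OB(OC1(C)C)B1OC(C)(C)C(C)(C)O1
Why: Miyaura borylation of the aryl bromide (acetate-assisted transmetalation) is neutral enough for the silyl and benzyl ethers.

Step 13
Reactants: 11 enol triflate; 17 arylboronate
Product: 18 enol silyl ether dimer: the upper (2R)-3-[(tert-butyldimethylsilyl)oxy]-2H-chromene of 12 carrying at C4 the C6′ carbon of the lower (2R,3S,4S)-bis-silyl chromane of 15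
Conditions: Pd(OAc)2 (5 mol %), SPhos (10 mol %), K3PO4, toluene/H2O (10:1), 70 °C
Reagents that add atoms: none
Why: Suzuki–Miyaura coupling of an enol triflate with an arylboronate forms the interflavan C4–C6′ bond at sp2 carbon, so no stereocentre is at stake here, and a bulky biaryl phosphine serves the hindered tetrasubstituted alkene.

Step 14
Reactants: 18 enol silyl ether dimer
Product: 19 ketone dimer: upper (2R,4S)-2,4-cis-4-aryl-flavan-3-one, lower unit as in 15
Conditions: Bu4NF (1.1 equiv), AcOH (1.5 equiv), THF, −20 → 0 °C, argon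
Reagents that add atoms: none
Why: buffered fluoride cleaves the silyl enol ether much faster than the hindered secondary silyl ethers, and the enol is protonated at C4 on the face opposite the C2 aryl group; the cis-2,4-diaryl ketone with both aryl groups pseudo-equatorial is also the expected thermodynamic epimer through the C3–C4 enol.

Step 15
Reactants: 19 ketone dimer
Product: 20 all-cis alcohol dimer: upper (2R,3R,4S)-2,3-cis-3,4-cis-4-aryl-flavan-3-ol, lower unit as in 15, eight benzyl ethers
Conditions: LiBH(s-Bu)3 (3 equiv), THF, −78 °C; AcOH quench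
Reagents that add atoms: none
Why: a bulky trialkylborohydride attacks the flavan-3-one on the face opposite both aryl groups (equatorial attack) and gives the axial 3-hydroxyl cis to the C2 and C4 aryl groups, as in the known oxidation–reduction route from 2,3-trans- to 2,3-cis-flavan-3-ols.

Step 16
Reactants: 20 all-cis alcohol dimer
Product: 21 octaphenol with the lower 3′- and 4′-oxygens still silylated: upper (2R,3R,4R), lower (2R,3S,4S)
Conditions: H2 (1 bar), Pd(OH)2/C, EtOAc/THF, rt
Reagents that add atoms: none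
Why: hydrogenolysis of the eight aryl benzyl ethers in a neutral aprotic solvent; the benzylic C4′ oxygen is kept as a bulky silyl ether, a poor leaving group, to suppress the C4–O hydrogenolysis known for free flavan-3,4-diols.

Step 17
Reactants: 21 bis-silyl octaphenol
Product: 22 target dimer: upper (2R,3R,4R) all-cis 4-aryl-flavan-3-ol linked from C4 to C6′ of the lower (2R,3R,4S)-2,3-cis-3,4-trans-flavan-3,4-diol
Conditions: Bu4NF, AcOH (excess), THF, rt, degassed
Reagents that add atoms: none
Why: acetic-acid-buffered fluoride desilylation is non-reductive and near neutral, so it should free the 3′- and 4′-hydroxyls without ionising the benzylic C4′–O bond or oxidising the catechols.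

**Compound list**

1 | pyrogallol | Oc1cccc(O)c1O | starting material
2 | 2,3-dihydroxycyclohex-2-en-1-one | O=C1CCCC(O)=C1O | intermediate
3 | 2,3-bis(benzyloxy)cyclohex-2-en-1-one | O=C1CCCC(OCc2ccccc2)=C1OCc1ccccc1 | intermediate
4 | ethyl 2-[(tert-butyldimethylsilyl)oxy]acetate | CCOC(=O)CO[Si](C)(C)C(C)(C)C | starting material
5 | 2,3-bis(benzyloxy)-6-{[(tert-butyldimethylsilyl)oxy]acetyl}cyclohex-2-en-1-one, drawn as the chelated enol | O=C(CO[Si](C)(C)C(C)(C)C)C1=C(O)C(OCc2ccccc2)=C(OCc2ccccc2)CC1 | intermediate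
6 | (Z)-1,3-bis(trimethylsilyloxy)diene on the dihydro ring A | C[Si](C)(C)OC1=C(/C(O[Si](C)(C)C)=C/O[Si](C)(C)C(C)(C)C)CCC(OCc2ccccc2)=C1OCc1ccccc1 | intermediate
7 | 3,4-bis(benzyloxy)benzaldehyde | O=Cc1ccc(OCc2ccccc2)c(OCc2ccccc2)c1 | starting material
8 | silylated aldol adduct, R at the carbinol carbon, C3 epimers | C[Si](C)(C)O[C@H](c1ccc(OCc2ccccc2)c(OCc2ccccc2)c1)C(O[Si](C)(C)C(C)(C)C)C(=O)C1=C(O[Si](C)(C)C)C(OCc2ccccc2)=C(OCc2ccccc2)CC1 | intermediate (not isolated)
9 | (2R)-2-[3,4-bis(benzyloxy)phenyl]-7,8-bis(benzyloxy)-3-[(tert-butyldimethylsilyl)oxy]-2,3,5,6-tetrahydro-4H-chromen-4-one, C3 epimers | O=C1C(O[Si](C)(C)C(C)(C)C)[C@@H](c2ccc(OCc3ccccc3)c(OCc3ccccc3)c2)OC2=C1CCC(OCc1ccccc1)=C2OCc1ccccc1 | intermediate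
10 | (2R)-2-[3,4-bis(benzyloxy)phenyl]-7,8-bis(benzyloxy)-3-[(tert-butyldimethylsilyl)oxy]chroman-4-one, C3 epimers | O=C1c2ccc(OCc3ccccc3)c(OCc3ccccc3)c2O[C@H](c2ccc(OCc3ccccc3)c(OCc3ccccc3)c2)C1O[Si](C)(C)C(C)(C)C | intermediate
11 | (2R)-enol triflate (3-silyloxy-2H-chromen-4-yl triflate) | FC(F)(F)S(=O)(=O)OC1=C(O[Si](C)(C)C(C)(C)C)[C@@H](c2ccc(OCc3ccccc3)c(OCc3ccccc3)c2)Oc2c1ccc(OCc1ccccc1)c2OCc1ccccc1 | intermediate
12 | (2R)-3-[(tert-butyldimethylsilyl)oxy]-2H-chromene | C1=C(O[Si](C)(C)C(C)(C)C)[C@@H](c2ccc(OCc3ccccc3)c(OCc3ccccc3)c2)Oc2c1ccc(OCc1ccccc1)c2OCc1ccccc1 | intermediate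
13 | (2R,3R,4S)-3-silyloxychroman-4-ylborane, 2,3-cis-3,4-trans | c1cc2c(c(OCc3ccccc3)c1OCc1ccccc1)O[C@H](c1ccc(OCc3ccccc3)c(OCc3ccccc3)c1)[C@H](O[Si](C)(C)C(C)(C)C)[C@H]2B | intermediate (not isolated)
14 | (2R,3R,4S)-3-silyloxychroman-4-ol, 2,3-cis-3,4-trans | c1cc2c(c(OCc3ccccc3)c1OCc1ccccc1)O[C@H](c1ccc(OCc3ccccc3)c(OCc3ccccc3)c1)[C@H](O[Si](C)(C)C(C)(C)C)[C@H]2O | intermediate
15 | (2R,3S,4S)-3,4-bis(silyloxy)chromane, 2,3-cis-3,4-trans | c1cc2c(c(OCc3ccccc3)c1OCc1ccccc1)O[C@H](c1ccc(OCc3ccccc3)c(OCc3ccccc3)c1)[C@H](O[Si](C)(C)C(C)(C)C)[C@H]2O[Si](C)(C)C(C)(C)C | intermediate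
16 | 6-bromo derivative of 15 | Brc1cc2c(c(OCc3ccccc3)c1OCc1ccccc1)O[C@H](c1ccc(OCc3ccccc3)c(OCc3ccccc3)c1)[C@H](O[Si](C)(C)C(C)(C)C)[C@H]2O[Si](C)(C)C(C)(C)C | intermediate
17 | 6-(pinacolboryl) derivative of 15 | CC1(C)OB(OC1(C)C)c1cc2c(c(OCc3ccccc3)c1OCc1ccccc1)O[C@H](c1ccc(OCc3ccccc3)c(OCc3ccccc3)c1)[C@H](O[Si](C)(C)C(C)(C)C)[C@H]2O[Si](C)(C)C(C)(C)C | intermediate
18 | enol silyl ether dimer (upper 2R; lower 2R,3S,4S) | O(Cc9ccccc9)c1ccc([C@H]2Oc3c(ccc(OCc9ccccc9)c3OCc9ccccc9)C(c3cc4c(c(OCc9ccccc9)c3OCc9ccccc9)O[C@H](c3ccc(OCc9ccccc9)c(OCc9ccccc9)c3)[C@H](O[Si](C)(C)C(C)(C)C)[C@H]4O[Si](C)(C)C(C)(C)C)=C2O[Si](C)(C)C(C)(C)C)cc1OCc9ccccc9 | intermediate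
19 | ketone dimer (upper 2R,4S, 2,4-cis; lower 2R,3S,4S) | O(Cc9ccccc9)c1ccc([C@H]2Oc3c(ccc(OCc9ccccc9)c3OCc9ccccc9)[C@@H](c3cc4c(c(OCc9ccccc9)c3OCc9ccccc9)O[C@H](c3ccc(OCc9ccccc9)c(OCc9ccccc9)c3)[C@H](O[Si](C)(C)C(C)(C)C)[C@H]4O[Si](C)(C)C(C)(C)C)C2=O)cc1OCc9ccccc9 | intermediate
20 | all-cis alcohol dimer (upper 2R,3R,4S; lower 2R,3S,4S) | O(Cc9ccccc9)c1ccc([C@H]2Oc3c(ccc(OCc9ccccc9)c3OCc9ccccc9)[C@@H](c3cc4c(c(OCc9ccccc9)c3OCc9ccccc9)O[C@H](c3ccc(OCc9ccccc9)c(OCc9ccccc9)c3)[C@H](O[Si](C)(C)C(C)(C)C)[C@H]4O[Si](C)(C)C(C)(C)C)[C@H]2O)cc1OCc9ccccc9 | intermediate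
21 | bis-silyl octaphenol (upper 2R,3R,4R; lower 2R,3S,4S) | Oc1ccc([C@H]2Oc3c(ccc(O)c3O)[C@@H](c3cc4c(c(O)c3O)O[C@H](c3ccc(O)c(O)c3)[C@H](O[Si](C)(C)C(C)(C)C)[C@H]4O[Si](C)(C)C(C)(C)C)[C@H]2O)cc1O | intermediate
22 | target dimer (upper 2R,3R,4R; lower 2R,3R,4S) | Oc1ccc([C@H]2Oc3c(ccc(O)c3O)[C@@H](c3cc4c(c(O)c3O)O[C@H](c3ccc(O)c(O)c3)[C@H](O)[C@H]4O)[C@H]2O)cc1O | target

**Totals**

Total step count: 17. Longest linear sequence: 17 steps (1 → 11 → 17 → 22; the upper half joins as a second portion of 11 in step 13).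

**Three steps most likely to fail**

Risk 1, step 5. The ring-fused diene with a silyloxy group on its reacting terminus may give low enantioface selectivity. Ionisation at the electron-rich benzylic C2 during the acid stage may erode the enantiomeric purity. The diene may also be consumed by oxidation or hydrolysis before it reacts. Fallback by the chalcone epoxide route, which closes ring C through O1–C2 instead: it sets out from 7 and comes back at 10. Commercial 1-(2,3,4-trihydroxyphenyl)ethanone is benzylated at the two unchelated hydroxyls (BnBr, K2CO3, DMF) to 1-[3,4-bis(benzyloxy)-2-hydroxyphenyl]ethanone F1. The chelated phenol is protected (MOMCl, NaH, THF) to give 1-[3,4-bis(benzyloxy)-2-(methoxymethoxy)phenyl]ethanone F2. Claisen–Schmidt condensation with 7 (KOH, EtOH) gives the (E)-chalcone F3. Juliá–Colonna epoxidation (polyleucine of the enantiomer that gives the αR,βS product, urea–H2O2, DBU, THF) gives the trans-epoxy ketone F4. HCl in MeOH removes the acetal, and the phenol opens the epoxide at the benzylic carbon with inversion to the (2R,3R)-trans-dihydroflavonol F5. Silylation (tBuMe2SiOTf, 2,6-lutidine) then gives 10 as its single 2,3-trans epimer.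

Risk 2, step 15. The hydride may act as a base on the acidic, doubly benzylic C4–H (enolisation instead of reduction). The ketone may also sit as the wrong C4 epimer, so that the hydride enters on the wrong face. Fallback that sets C3 and C4 by one syn addition instead of by the ketone: it sets out from 18 and comes back at 22. Hydrogenation of the tetrasubstituted enol ether over Pd(OH)2/C (H2, 4 bar, EtOAc/THF) should add hydrogen to the face opposite the C2 aryl group, as in the known cis-hydrogenation of 3,4-disubstituted 2H-chromenes, while the benzyl ethers are cleaved. This gives the all-cis tris-silyl octaphenol F6, and Bu4NF/AcOH then gives 22.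

Risk 3, step 16. Hydrogenolysis may also cut the benzylic C4′–O bond of the lower unit, or the silyl ethers may be lost on the catalyst. Fallback that carries C4′ through the hydrogenolysis as a ketone: it sets out from 20 and comes back at 22. Bu4NF (THF) frees the lower diol to give the octabenzyl triol F7. MnO2 (CH2Cl2) oxidises only the benzylic 4′-hydroxyl, giving the octabenzyl 4′-ketone F8. H2 over Pd(OH)2/C in EtOAc removes the benzyl groups with the aryl ketone intact, giving the octaphenol 4′-ketone F9. Me4NBH(OAc)3 (MeCN/AcOH, −20 °C) then delivers hydride from the 3′-hydroxyl to the same face, giving the 3′,4′-trans diol 22.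

**Further compounds**

F1 | step 5 | 1-[3,4-bis(benzyloxy)-2-hydroxyphenyl]ethanone | CC(=O)c1ccc(OCc2ccccc2)c(OCc2ccccc2)c1O
F2 | step 5 | 1-[3,4-bis(benzyloxy)-2-(methoxymethoxy)phenyl]ethanone | CC(=O)c1ccc(OCc2ccccc2)c(OCc2ccccc2)c1OCOC
F3 | step 5 | (2E)-1-[3,4-bis(benzyloxy)-2-(methoxymethoxy)phenyl]-3-[3,4-bis(benzyloxy)phenyl]prop-2-en-1-one | COCOc1c(OCc2ccccc2)c(OCc2ccccc2)ccc1C(=O)/C=C/c1ccc(OCc2ccccc2)c(OCc2ccccc2)c1
F4 | step 5 | [(2R,3S)-3-[3,4-bis(benzyloxy)phenyl]oxiran-2-yl][3,4-bis(benzyloxy)-2-(methoxymethoxy)phenyl]methanone | COCOc1c(OCc2ccccc2)c(OCc2ccccc2)ccc1C(=O)[C@@H]1O[C@H]1c1ccc(OCc2ccccc2)c(OCc2ccccc2)c1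
F5 | step 5 | (2R,3R)-2-[3,4-bis(benzyloxy)phenyl]-7,8-bis(benzyloxy)-3-hydroxychroman-4-one (2,3-trans) | O=C1c2ccc(OCc9ccccc9)c(OCc9ccccc9)c2O[C@H](c2ccc(OCc9ccccc9)c(OCc9ccccc9)c2)[C@H]1O
F6 | step 15 | all-cis tris-silyl octaphenol (upper 3-O-silyl, lower 3′,4′-di-O-silyl) | Oc1ccc([C@H]2Oc3c(ccc(O)c3O)[C@@H](c3cc4c(c(O)c3O)O[C@H](c3ccc(O)c(O)c3)[C@H](O[Si](C)(C)C(C)(C)C)[C@H]4O[Si](C)(C)C(C)(C)C)[C@H]2O[Si](C)(C)C(C)(C)C)cc1O
F7 | step 16 | octabenzyl triol (20 without silyl groups) | O(Cc9ccccc9)c1ccc([C@H]2Oc3c(ccc(OCc9ccccc9)c3OCc9ccccc9)[C@@H](c3cc4c(c(OCc9ccccc9)c3OCc9ccccc9)O[C@H](c3ccc(OCc9ccccc9)c(OCc9ccccc9)c3)[C@H](O)[C@H]4O)[C@H]2O)cc1OCc9ccccc9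
F8 | step 16 | octabenzyl lower 4′-ketone | O(Cc9ccccc9)c1ccc([C@H]2Oc3c(ccc(OCc9ccccc9)c3OCc9ccccc9)[C@@H](c3cc4c(c(OCc9ccccc9)c3OCc9ccccc9)O[C@H](c3ccc(OCc9ccccc9)c(OCc9ccccc9)c3)[C@H](O)C4=O)[C@H]2O)cc1OCc9ccccc9
F9 | step 16 | octaphenol lower 4′-ketone | Oc1ccc([C@H]2Oc3c(ccc(O)c3O)[C@@H](c3cc4c(c(O)c3O)O[C@H](c3ccc(O)c(O)c3)[C@H](O)C4=O)[C@H]2O)cc1O
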